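The trap is to set the side step against the opening step at the charge and stop there.

    starting material → intermediate A (k1 = 0.032 min⁻¹)
    intermediate A ⇌ intermediate B (K2 = 0.41, k2 = 0.0026 min⁻¹)
    intermediate B → target (k3 = 0.0063 min⁻¹)
    starting material + intermediate A → side product (k4 = 0.41 M⁻¹ min⁻¹)

all flasks: time 10 h
- grey: starting material 8.0 mM
- red: starting material 12 mM
- green: starting material 20 mM
- violet: starting material 30 mM
- amber: starting material 50 mM

- in percentages every species weighs as the starting material in it: one side product counts as two
- "hardly changes" means that all values lie within two and a half points (for a concentration: within two and a half percent of the largest)
- run time (grey): 10 h

1. share of target in all that became target or side product for grey, red, green, violet, amber, in this order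
2. the course of these numbers from the first flask to the last (rises all the way / hardly changes / falls, then rises / rises, then falls / falls all the way)

In amber, intermediate A stays below the 50 mM charged, so the rate at which the side step takes starting material stays under 0.641 of the rate of the opening step, and at the start the side step does not run at all. Yet I reckon that amber loses about a third of its charge to side product.

The balance of the starting material clears this up. Let S and A be the concentrations of starting material and intermediate A, and c the charge. I define C, the concentration of intermediate A at which the side step consumes starting material as fast as the opening step, 78.0 mM. The side step lowers S and A together, so dividing their balances removes time: each unit of S lost yields (C−A)/(C+A) of A. A side event therefore costs twice, one unit of S and one of A already made. Integrated over the whole of S and shortened to a simple fraction, the lost part is c/(c+C). Intermediate A also leaks forward, which trims this by 0.925. For amber the loss L is 36.1 %, a third, so the share of target tends to 63.9 % once the intermediates have passed on, and stands lower before that. My reckoning stops here, without the time course.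

The forecast gives 82.6 %, 76.4 %, 66.7 %, 57.8 % and 46.4 %, from an early fast phase followed by a slow chain: “It falls steadily”.

The simulation gives 82.5 %, 76.0 %, 66.0 %, 57.0 % and 45.1 %; the course falls all the way, and the forecast holds within its margin.

Amber's side product reads 35.1 % at 10.0 h, beside the 36.1 % I reckoned. For grey, the same rule gives 8.60 %, and the flask reads 8.54 %, which leaves 91.4 % for target. Grey's share is lower than that at 10.0 h, and the main reason is the reading at that time and not ten times later. Intermediate A still holds 41.8 % of the charge then. With the reading at 10.0 h taken away and grey read at 100 h instead, its share stands at 91.4 %.

The rate constants stand for no real mixture.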